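## Retrosynthetic overview

1. Target ⇒ its TBS ether ⇒ cut the C(sp3)–C(sp2) bond between the methyl-bearing carbon on ring B (central pyrone) and the trisubstituted alkene: a racemic pyronylic chloride (western fragment) and an (E)-alkenyl bromide (eastern fragment, ring A) are joined by an enantioconvergent nickel reductive coupling (new).
2. Both anti pyrone–CH(Me)–CH(O) units ⇒ lateral (vinylogous) Mukaiyama aldol of one silyl dienol ether of 2,6-diethyl-3,5-dimethyl-4-pyrone (new, catalytic, asymmetric): with propanal for the western fragment, with a chiral β-propanoyloxy aldehyde for the eastern fragment.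
3. That aldehyde ⇒ anti-crotylboration of (E)-3-bromo-2-methylacrolein, propanoylation, ozonolysis.
4. Ring order: the pyrone ring is made once (pentan-3-one + propanoic acid) before any stereocentre exists; one copy becomes ring B, a second copy ring A; no ring is formed later.

Assumption: the sense of induction of the chiral catalysts in steps 3, 7, 10 and 12 is assigned by analogy with their closest known relatives and would be confirmed on the first run (both enantiomers of each catalyst are available).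

Abbreviations: TBS = tert-butyldimethylsilyl; PPA = polyphosphoric acid; DMAP = 4-(dimethylamino)pyridine; dme = 1,2-dimethoxyethane; DMA = N,N-dimethylacetamide. BPA = the pentane-1,5-diyl-linked bisphosphoramide in which each P(=O) carries one NMe end of N,N'-dimethylpentane-1,5-diamine and both NMe groups of one N,N'-dimethyl-1,1'-binaphthyl-2,2'-diamine (seven-membered diazaphosphepine 4-oxide); (R,R) means both binaphthyl units are R. TRIP = 3,3'-bis(2,4,6-triisopropylphenyl)-1,1'-binaphthyl-2,2'-diyl hydrogen phosphate. IndaBOX = 2,2'-(cyclopropane-1,1-diyl)bis(3a,8a-dihydro-8H-indeno[1,2-d]oxazole).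

## Route

Step 1
Reactants: 1 pentan-3-one; 2 propanoic acid (2.2 equiv)
Product: 4 2,6-diethyl-3,5-dimethyl-4H-pyran-4-one, via 4,6-dimethylnonane-3,5,7-trione 3 (not isolated)
Conditions: PPA, 100 °C; ice/H2O
Reagents that add atoms: none
Why: PPA-mediated double C-acylation of the ketone by propanoic acid gives the 1,3,5-triketone, which cyclodehydrates to the 4-pyrone (classical polyphosphoric acid pyrone synthesis); no stereocentre is formed.

Step 2
Reactants: 4 2,6-diethyl-3,5-dimethyl-4H-pyran-4-one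
Product: 5 (2Z)-4-[tert-butyl(dimethyl)silyl]oxy-6-ethyl-2-ethylidene-3,5-dimethyl-2H-pyran
Conditions: tBuMe2SiOTf (1.05 equiv), Et3N (1.3 equiv), CH2Cl2, 0 °C to rt; pentane, filtration, bulb-to-bulb distillation
Reagents that add atoms: tert-butyldimethylsilyl trifluoromethanesulfonate, CC(C)(C)[Si](C)(C)OS(=O)(=O)C(F)(F)F
Why: Soft enolisation of a vinylogous ester: O-silylation of the pyrone carbonyl acidifies the lateral CH2, which Et3N removes to give the cross-conjugated silyl dienol ether (pyrylium anhydro-base formation); the Z geometry avoids allylic 1,3-strain with the ring C3 methyl, and the symmetry of 4 makes both ethyl groups equivalent.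

Step 3
Reactants: 5 (2Z)-4-[tert-butyl(dimethyl)silyl]oxy-6-ethyl-2-ethylidene-3,5-dimethyl-2H-pyran; 6 propanal (1.5 equiv)
Product: 8 2-ethyl-6-[(2S,3S)-3-hydroxypentan-2-yl]-3,5-dimethyl-4H-pyran-4-one, via trichlorosilyl ether 7 (not isolated)
Conditions: SiCl4 (1.1 equiv), (R,R)-BPA (5 mol %), iPr2NEt (10 mol %), CH2Cl2, −78 °C; then sat. aq NaHCO3, 0 °C
Reagents that add atoms: none
Why: Proposed new method: catalytic enantio- and anti-selective vinylogous Mukaiyama aldol at the lateral carbon of a 4-pyrone; the chiral bisphosphoramide ionises SiCl4 to a chlorosilyl cation that binds propanal, the electron-rich exocyclic carbon of 5 (the only site whose attack restores the pyrone) adds to the aldehyde Re face through an open transition state that keeps the bulky silicon-bound oxygen and the aldehyde ethyl group away from the lateral methyl and the ring, which gives the anti pair and sets C2 (S) and C3 (S) of the side chain, and rearomatisation with loss of TBSCl drives the step; the closest known reaction is the Lewis-base-activated SiCl4 vinylogous aldol of γ-methyl silyl dienol ethers of unsaturated esters and amides, which is γ- and anti-selective and tolerates amide-like Lewis-basic products.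

Step 4
Reactants: 8 2-ethyl-6-[(2S,3S)-3-hydroxypentan-2-yl]-3,5-dimethyl-4H-pyran-4-one
Product: 9 2-[(2S,3S)-3-[tert-butyl(dimethyl)silyl]oxypentan-2-yl]-6-ethyl-3,5-dimethyl-4H-pyran-4-one
Conditions: tBuMe2SiCl, imidazole, DMF, rt to 40 °C
Reagents that add atoms: tert-butyldimethylsilyl chloride, CC(C)(C)[Si](C)(C)Cl
Why: Standard imidazole-promoted silylation of the secondary alcohol under non-enolising conditions; no stereocentre is touched.

Step 5
Reactants: 9 2-[(2S,3S)-3-[tert-butyl(dimethyl)silyl]oxypentan-2-yl]-6-ethyl-3,5-dimethyl-4H-pyran-4-one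
Product: 11 2-[(2S,3S)-3-[tert-butyl(dimethyl)silyl]oxypentan-2-yl]-6-(1-chloroethyl)-3,5-dimethyl-4H-pyran-4-one (both epimers at the CHCl carbon), via silyl dienol ether 10 (not isolated)
Conditions: Me3SiOTf (1.15 equiv), Et3N (1.2 equiv), CH2Cl2, −78 to 0 °C; then N-chlorosuccinimide (1.2 equiv), −78 to 0 °C; H2O
Reagents that add atoms: N-chlorosuccinimide, O=C1CCC(=O)N1Cl
Why: Soft enolisation as in step 2 occurs at the unbranched ethyl group (the branched side would need a tetrasubstituted exocyclic alkene, so its stereocentre is not touched), and electrophilic chlorination of the silyl dienol ether takes place at the exocyclic carbon because only that restores the pyrone (silyl enol ether α-halogenation); the C–Cl centre forms as both epimers, which is irrelevant because step 12 is stereoconvergent.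

Step 6
Reactants: 12 2-methylprop-2-enal
Product: 14 (2E)-3-bromo-2-methylprop-2-enal, via 2,3-dibromo-2-methylpropanal 13 (not isolated)
Conditions: Br2, CH2Cl2, −78 to 0 °C; then Et3N, 0 °C to rt; distillation
Reagents that add atoms: bromine, BrBr
Why: Bromine addition to the alkene followed by E2 dehydrobromination (the α-carbon has no hydrogen, so HBr is lost across C2–C3) gives the conjugated β-bromo enal as the more stable E isomer.

Step 7
Reactants: 14 (2E)-3-bromo-2-methylprop-2-enal; 15 2-[(2E)-but-2-en-1-yl]-4,4,5,5-tetramethyl-1,3,2-dioxaborolane (1.2 equiv)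
Product: 17 (1E,3R,4R)-1-bromo-2,4-dimethylhexa-1,5-dien-3-ol, via pinacol borate 16 (not isolated)
Conditions: (R)-TRIP (5 mol %), toluene, −30 °C; then H2O
Reagents that add atoms: none
Why: Chiral phosphoric acid-catalysed crotylboration through a closed chair (Zimmerman–Traxler-type) transition state; the E-crotyl geometry gives the anti pair and the (R)-acid directs attack to the aldehyde Re face, setting C3 (R) and C4 (R).

Step 8
Reactants: 17 (1E,3R,4R)-1-bromo-2,4-dimethylhexa-1,5-dien-3-ol
Product: 18 (1E,3R,4R)-1-bromo-2,4-dimethylhexa-1,5-dien-3-yl propanoate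
Conditions: (EtCO)2O, Et3N, DMAP (5 mol %), CH2Cl2, 0 °C to rt
Reagents that add atoms: propanoic anhydride, CCC(=O)OC(=O)CC
Why: DMAP-catalysed acylation of the secondary allylic alcohol installs the propanoate of the target with retention of configuration.

Step 9
Reactants: 18 (1E,3R,4R)-1-bromo-2,4-dimethylhexa-1,5-dien-3-yl propanoate
Product: 20 (1E,3R,4S)-1-bromo-2,4-dimethyl-5-oxopent-1-en-3-yl propanoate, via ozonide 19 (not isolated)
Conditions: O3, CH2Cl2, −78 °C (stopped at first blue colour); then PPh3, −78 °C to rt; used crude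
Reagents that add atoms: ozone, [O-][O+]=O
Why: Ozonolysis with reductive work-up cleaves the electron-richer terminal vinyl group while the bromine- and acyloxy-deactivated trisubstituted alkene is spared; the α-stereocentre survives because the aldehyde is kept cold and used directly (its descriptor changes to S only through priority rules).

Step 10
Reactants: 20 (1E,3R,4S)-1-bromo-2,4-dimethyl-5-oxopent-1-en-3-yl propanoate; 5 (2Z)-4-[tert-butyl(dimethyl)silyl]oxy-6-ethyl-2-ethylidene-3,5-dimethyl-2H-pyran (1.5 equiv)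
Product: 22 (1E,3R,4R,5R,6R)-1-bromo-6-(6-ethyl-3,5-dimethyl-4-oxo-4H-pyran-2-yl)-5-hydroxy-2,4-dimethylhept-1-en-3-yl propanoate, via trichlorosilyl ether 21 (not isolated)
Conditions: SiCl4 (1.1 equiv), (S,S)-BPA (5 mol %), iPr2NEt (10 mol %), CH2Cl2, −78 °C; then sat. aq NaHCO3, 0 °C
Reagents that add atoms: none
Why: Proposed new method: second use of the lateral vinylogous Mukaiyama aldol of step 3, now with the enantiomeric catalyst on a chiral aldehyde; catalyst-directed Si-face attack coincides with Felkin–Anh control by the α-methyl group and 1,3-anti induction by the β-acyloxy group of 20 (matched case), and the open transition state again gives the anti pyrone-methyl/hydroxyl pair, setting C5 (R) and C6 (R); the closest known reactions are the Lewis-base-activated SiCl4 vinylogous aldol and Felkin-controlled Mukaiyama aldols of anti α-methyl-β-oxy aldehydes.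

Step 11
Reactants: 22 (1E,3R,4R,5R,6R)-1-bromo-6-(6-ethyl-3,5-dimethyl-4-oxo-4H-pyran-2-yl)-5-hydroxy-2,4-dimethylhept-1-en-3-yl propanoate
Product: 23 (1E,3R,4R,5R,6R)-5-acetoxy-1-bromo-6-(6-ethyl-3,5-dimethyl-4-oxo-4H-pyran-2-yl)-2,4-dimethylhept-1-en-3-yl propanoate
Conditions: Ac2O, pyridine, DMAP (10 mol %), CH2Cl2, 0 °C
Reagents that add atoms: acetic anhydride, CC(=O)OC(C)=O
Why: DMAP-catalysed acetylation of the hindered secondary alcohol at 0 °C is fast enough to outrun 1,3-migration of the propanoate and is too weakly basic to eliminate the β-acyloxy group.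

Step 12
Reactants: 11 2-[(2S,3S)-3-[tert-butyl(dimethyl)silyl]oxypentan-2-yl]-6-(1-chloroethyl)-3,5-dimethyl-4H-pyran-4-one (1.3 equiv, epimer mixture); 23 (1E,3R,4R,5R,6R)-5-acetoxy-1-bromo-6-(6-ethyl-3,5-dimethyl-4-oxo-4H-pyran-2-yl)-2,4-dimethylhept-1-en-3-yl propanoate
Product: 24 (2S,3E,5R,6R,7R,8R)-7-acetoxy-2-{6-[(2S,3S)-3-[tert-butyl(dimethyl)silyl]oxypentan-2-yl]-3,5-dimethyl-4-oxo-4H-pyran-2-yl}-8-(6-ethyl-3,5-dimethyl-4-oxo-4H-pyran-2-yl)-4,6-dimethylnon-3-en-5-yl propanoate
Conditions: NiCl2·dme (10 mol %), (3aR,3a'R,8aS,8a'S)-IndaBOX (12 mol %), Mn powder (3 equiv), NaI (0.5 equiv), DMA, 0 °C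
Reagents that add atoms: none
Why: Proposed new method: enantioconvergent nickel-catalysed reductive cross-electrophile coupling of a racemic 2-(1-chloroethyl)-4-pyrone with a trisubstituted alkenyl bromide; zerovalent nickel inserts into the C–Br bond of 23 with retention of the E geometry, the pyronylic chloride (iodide after exchange with NaI) is reduced to a planar radical stabilised by the vinylogous carbonyl, the chiral alkenylnickel captures it, and reductive elimination from trivalent nickel sets C2 (S) under ligand control whatever the configuration of 11, with manganese turning the catalyst over under neutral conditions that do not epimerise the new doubly activated C–H; the closest known reaction is the nickel/bis(oxazoline)-catalysed asymmetric reductive coupling of racemic secondary benzylic chlorides with alkenyl bromides.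

Step 13
Reactants: 24 (2S,3E,5R,6R,7R,8R)-7-acetoxy-2-{6-[(2S,3S)-3-[tert-butyl(dimethyl)silyl]oxypentan-2-yl]-3,5-dimethyl-4-oxo-4H-pyran-2-yl}-8-(6-ethyl-3,5-dimethyl-4-oxo-4H-pyran-2-yl)-4,6-dimethylnon-3-en-5-yl propanoate
Product: 25 (2S,3E,5R,6R,7R,8R)-7-acetoxy-8-(6-ethyl-3,5-dimethyl-4-oxo-4H-pyran-2-yl)-2-{6-[(2S,3S)-3-hydroxypentan-2-yl]-3,5-dimethyl-4-oxo-4H-pyran-2-yl}-4,6-dimethylnon-3-en-5-yl propanoate (CNP0265513.1)
Conditions: HF·pyridine, pyridine, THF, 0 °C to rt
Reagents that add atoms: none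
Why: Buffered fluoride desilylation removes the TBS ether without touching the acetate, the propanoate or the base-sensitive allylic/pyronylic C–H, so all seven stereocentres and the E alkene are retained.

## Compound list

1 | pentan-3-one | CCC(=O)CC | starting material
2 | propanoic acid | CCC(=O)O | starting material
3 | 4,6-dimethylnonane-3,5,7-trione | CCC(=O)C(C)C(=O)C(C)C(=O)CC | intermediate (not isolated)
4 | 2,6-diethyl-3,5-dimethyl-4H-pyran-4-one | CCc1oc(CC)c(C)c(=O)c1C | intermediate
5 | (2Z)-4-[tert-butyl(dimethyl)silyl]oxy-6-ethyl-2-ethylidene-3,5-dimethyl-2H-pyran | C/C=C1\OC(CC)=C(C)C(O[Si](C)(C)C(C)(C)C)=C1C | intermediate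
6 | propanal | CCC=O | starting material
7 | 2-ethyl-3,5-dimethyl-6-[(2S,3S)-3-(trichlorosilyloxy)pentan-2-yl]-4H-pyran-4-one | CCc1oc([C@@H](C)[C@@H](O[Si](Cl)(Cl)Cl)CC)c(C)c(=O)c1C | intermediate (not isolated)
8 | 2-ethyl-6-[(2S,3S)-3-hydroxypentan-2-yl]-3,5-dimethyl-4H-pyran-4-one | CCc1oc([C@@H](C)[C@@H](O)CC)c(C)c(=O)c1C | intermediate
9 | 2-[(2S,3S)-3-[tert-butyl(dimethyl)silyl]oxypentan-2-yl]-6-ethyl-3,5-dimethyl-4H-pyran-4-one | CCc1oc([C@@H](C)[C@@H](O[Si](C)(C)C(C)(C)C)CC)c(C)c(=O)c1C | intermediate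
10 | (2Z)-6-[(2S,3S)-3-[tert-butyl(dimethyl)silyl]oxypentan-2-yl]-2-ethylidene-3,5-dimethyl-4-(trimethylsilyloxy)-2H-pyran | C/C=C1\OC([C@@H](C)[C@@H](O[Si](C)(C)C(C)(C)C)CC)=C(C)C(O[Si](C)(C)C)=C1C | intermediate (not isolated)
11 | 2-[(2S,3S)-3-[tert-butyl(dimethyl)silyl]oxypentan-2-yl]-6-(1-chloroethyl)-3,5-dimethyl-4H-pyran-4-one, both epimers at the CHCl carbon | CC(Cl)c1oc([C@@H](C)[C@@H](O[Si](C)(C)C(C)(C)C)CC)c(C)c(=O)c1C | intermediate
12 | 2-methylprop-2-enal (methacrolein) | CC(=C)C=O | starting material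
13 | 2,3-dibromo-2-methylpropanal (racemic) | CC(Br)(CBr)C=O | intermediate (not isolated)
14 | (2E)-3-bromo-2-methylprop-2-enal | O=C/C(C)=C/Br | intermediate
15 | 2-[(2E)-but-2-en-1-yl]-4,4,5,5-tetramethyl-1,3,2-dioxaborolane | C/C=C/CB1OC(C)(C)C(C)(C)O1 | starting material
16 | 2-{[(1E,3R,4R)-1-bromo-2,4-dimethylhexa-1,5-dien-3-yl]oxy}-4,4,5,5-tetramethyl-1,3,2-dioxaborolane | CC1(C)OB(O[C@@H](/C(C)=C/Br)[C@H](C)C=C)OC1(C)C | intermediate (not isolated)
17 | (1E,3R,4R)-1-bromo-2,4-dimethylhexa-1,5-dien-3-ol | O[C@@H](/C(C)=C/Br)[C@H](C)C=C | intermediate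
18 | (1E,3R,4R)-1-bromo-2,4-dimethylhexa-1,5-dien-3-yl propanoate | CCC(=O)O[C@@H](/C(C)=C/Br)[C@H](C)C=C | intermediate
19 | (1E,3R,4S)-1-bromo-2-methyl-4-(1,2,4-trioxolan-3-yl)pent-1-en-3-yl propanoate, both epimers at the trioxolane carbon | CCC(=O)O[C@@H](/C(C)=C/Br)[C@H](C)C1OCOO1 | intermediate (not isolated)
20 | (1E,3R,4S)-1-bromo-2,4-dimethyl-5-oxopent-1-en-3-yl propanoate | CCC(=O)O[C@@H](/C(C)=C/Br)[C@H](C)C=O | intermediate
21 | (1E,3R,4S,5R,6R)-1-bromo-6-(6-ethyl-3,5-dimethyl-4-oxo-4H-pyran-2-yl)-2,4-dimethyl-5-(trichlorosilyloxy)hept-1-en-3-yl propanoate | CCC(=O)O[C@@H](/C(C)=C/Br)[C@H](C)[C@@H](O[Si](Cl)(Cl)Cl)[C@@H](C)c1oc(CC)c(C)c(=O)c1C | intermediate (not isolated)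
22 | (1E,3R,4R,5R,6R)-1-bromo-6-(6-ethyl-3,5-dimethyl-4-oxo-4H-pyran-2-yl)-5-hydroxy-2,4-dimethylhept-1-en-3-yl propanoate | CCC(=O)O[C@@H](/C(C)=C/Br)[C@H](C)[C@@H](O)[C@@H](C)c1oc(CC)c(C)c(=O)c1C | intermediate
23 | (1E,3R,4R,5R,6R)-5-acetoxy-1-bromo-6-(6-ethyl-3,5-dimethyl-4-oxo-4H-pyran-2-yl)-2,4-dimethylhept-1-en-3-yl propanoate | CCC(=O)O[C@@H](/C(C)=C/Br)[C@H](C)[C@@H](OC(C)=O)[C@@H](C)c1oc(CC)c(C)c(=O)c1C | intermediate
24 | (2S,3E,5R,6R,7R,8R)-7-acetoxy-2-{6-[(2S,3S)-3-[tert-butyl(dimethyl)silyl]oxypentan-2-yl]-3,5-dimethyl-4-oxo-4H-pyran-2-yl}-8-(6-ethyl-3,5-dimethyl-4-oxo-4H-pyran-2-yl)-4,6-dimethylnon-3-en-5-yl propanoate | CCC(=O)O[C@@H](/C(C)=C/[C@H](C)c1oc([C@@H](C)[C@@H](O[Si](C)(C)C(C)(C)C)CC)c(C)c(=O)c1C)[C@H](C)[C@@H](OC(C)=O)[C@@H](C)c1oc(CC)c(C)c(=O)c1C | intermediate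
25 | (2S,3E,5R,6R,7R,8R)-7-acetoxy-8-(6-ethyl-3,5-dimethyl-4-oxo-4H-pyran-2-yl)-2-{6-[(2S,3S)-3-hydroxypentan-2-yl]-3,5-dimethyl-4-oxo-4H-pyran-2-yl}-4,6-dimethylnon-3-en-5-yl propanoate | CCC(=O)O[C@@H](/C(C)=C/[C@H](C)c1oc([C@@H](C)[C@@H](O)CC)c(C)c(=O)c1C)[C@H](C)[C@@H](OC(C)=O)[C@@H](C)c1oc(CC)c(C)c(=O)c1C | target

## Step count and risk

Total step count: 13.
Longest linear sequence: 8 steps (12 → 14 → 17 → 18 → 20 → 22 → 23 → 24 → 25; steps 6 to 13).

Three steps most likely to fail:

**Step 3 (new lateral aldol, western fragment).** Unknowns are catalyst turnover in the presence of the Lewis-basic pyrone product, the anti/syn ratio and the enantioselectivity. Fallback with known chemistry, setting out from 4 and 6 and returning at 8: pyrone 4 is deprotonated at the lateral CH2 with LiN(iPr)2 (THF, −78 °C) to the lithium dienolate F1, which adds to propanal 6 (known lateral aldol of 2-ethyl-4-pyrones) to give the aldol stereoisomer mixture F2. Chromatography gives the racemic anti aldol F3. Acylation with vinyl acetate catalysed by Candida antarctica lipase B converts the faster-reacting (2R,3R)-enantiomer into the (2R,3R)-acetate F4 and leaves the (2S,3S)-alcohol, which is 8.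

**Step 10 (new lateral aldol on the chiral aldehyde).** In addition to the unknowns of step 3, aldehyde 20 can lose propanoic acid or epimerise. Fallback with known chemistry, setting out from 17 and returning at 23: alcohol 17 is silylated (Et3SiCl, imidazole) to the triethylsilyl ether F5. Ozonolysis (O3; PPh3) through the ozonide F6 gives the aldehyde F7, which is stable to base. The lithium dienolate F1 of pyrone 4 (THF, −78 °C) adds to F7 under Felkin–Anh control and, after chromatographic removal of the unwanted epimer at the pyrone-bearing carbon, gives the aldol F8. Acetylation (Ac2O, DMAP) gives the acetate F9, HF·pyridine removes the triethylsilyl group to give the alcohol F10, and propanoic anhydride/DMAP gives 23.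

**Step 12 (new nickel reductive coupling).** Risks are an untested electrophile class, homocoupling of either partner, insertion of zerovalent nickel into the allylic propanoate, and unknown ligand control at the pyronylic centre. Fallback with known chemistry, setting out from 11 and 23 and returning at 24: chloride 11 is converted with zinc dust/LiCl (THF) into the pyronylic zinc chloride F11, which is coupled with bromide 23 using Pd(PPh3)4 (Negishi coupling, alkene geometry retained). Without a chiral catalyst this gives 24 together with its C2 epimer F12 in about equal amounts; preparative HPLC separates them and 24 goes on to step 13. F12 is not recycled by base, because deprotonation at C2 would eliminate the allylic propanoate.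

## Further compounds

F1 | step 3 | lithium (2Z)-6-ethyl-2-ethylidene-3,5-dimethyl-2H-pyran-4-olate (lateral lithium dienolate of 4) | [Li+].C/C=C1\OC(CC)=C(C)C([O-])=C1C
F2 | step 3 | 2-ethyl-6-(3-hydroxypentan-2-yl)-3,5-dimethyl-4H-pyran-4-one, mixture of all four stereoisomers | CCc1oc(C(C)C(O)CC)c(C)c(=O)c1C
F3 | step 3 | racemic anti aldol, 1:1 mixture of the (2S,3S) and (2R,3R) isomers of F2 | CCc1oc([C@@H](C)[C@@H](O)CC)c(C)c(=O)c1C.CCc1oc([C@H](C)[C@H](O)CC)c(C)c(=O)c1C
F4 | step 3 | (2R,3R)-2-(6-ethyl-3,5-dimethyl-4-oxo-4H-pyran-2-yl)pentan-3-yl acetate | CCc1oc([C@H](C)[C@H](OC(C)=O)CC)c(C)c(=O)c1C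
F5 | step 10 | [(1E,3R,4R)-1-bromo-2,4-dimethylhexa-1,5-dien-3-yl]oxy(triethyl)silane | CC[Si](CC)(CC)O[C@@H](/C(C)=C/Br)[C@H](C)C=C
F6 | step 10 | 1,2,4-trioxolane (ozonide) formed from the vinyl group of F5, both epimers at the trioxolane carbon | CC[Si](CC)(CC)O[C@@H](/C(C)=C/Br)[C@H](C)C1OCOO1
F7 | step 10 | (2S,3R,4E)-5-bromo-2,4-dimethyl-3-(triethylsilyloxy)pent-4-enal | CC[Si](CC)(CC)O[C@@H](/C(C)=C/Br)[C@H](C)C=O
F8 | step 10 | 2-[(2R,3R,4R,5R,6E)-7-bromo-3-hydroxy-4,6-dimethyl-5-(triethylsilyloxy)hept-6-en-2-yl]-6-ethyl-3,5-dimethyl-4H-pyran-4-one | CC[Si](CC)(CC)O[C@@H](/C(C)=C/Br)[C@H](C)[C@@H](O)[C@@H](C)c1oc(CC)c(C)c(=O)c1C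
F9 | step 10 | (2R,3R,4R,5R,6E)-7-bromo-2-(6-ethyl-3,5-dimethyl-4-oxo-4H-pyran-2-yl)-4,6-dimethyl-5-(triethylsilyloxy)hept-6-en-3-yl acetate | CC[Si](CC)(CC)O[C@@H](/C(C)=C/Br)[C@H](C)[C@@H](OC(C)=O)[C@@H](C)c1oc(CC)c(C)c(=O)c1C
F10 | step 10 | (2R,3R,4S,5R,6E)-7-bromo-2-(6-ethyl-3,5-dimethyl-4-oxo-4H-pyran-2-yl)-5-hydroxy-4,6-dimethylhept-6-en-3-yl acetate | O[C@@H](/C(C)=C/Br)[C@H](C)[C@@H](OC(C)=O)[C@@H](C)c1oc(CC)c(C)c(=O)c1C
F11 | step 12 | chlorido{1-[6-[(2S,3S)-3-[tert-butyl(dimethyl)silyl]oxypentan-2-yl]-3,5-dimethyl-4-oxo-4H-pyran-2-yl]ethyl}zinc, both epimers at the zinc-bearing carbon | CC([Zn]Cl)c1oc([C@@H](C)[C@@H](O[Si](C)(C)C(C)(C)C)CC)c(C)c(=O)c1C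
F12 | step 12 | (2R,3E,5R,6R,7R,8R)-7-acetoxy-2-{6-[(2S,3S)-3-[tert-butyl(dimethyl)silyl]oxypentan-2-yl]-3,5-dimethyl-4-oxo-4H-pyran-2-yl}-8-(6-ethyl-3,5-dimethyl-4-oxo-4H-pyran-2-yl)-4,6-dimethylnon-3-en-5-yl propanoate (C2 epimer of 24) | CCC(=O)O[C@@H](/C(C)=C/[C@@H](C)c1oc([C@@H](C)[C@@H](O[Si](C)(C)C(C)(C)C)CC)c(C)c(=O)c1C)[C@H](C)[C@@H](OC(C)=O)[C@@H](C)c1oc(CC)c(C)c(=O)c1C
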